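Assumption: dimethyl squarate, 4-methylpent-3-enoic acid, ethynyltrimethylsilane and angelic acid are taken as purchasable. Target atoms are numbered ring C1 (side chain), C2 (OH), C3 (OCH3), C4 (CH3), C5 (OH), C6 (H), and side chain C1′ (=CH2), C2′, C3′ (stereocentre), C4′ to C6′ (prenyl part).

## The problem

Target 18 is a bisabolane-type hydroquinone: a pentasubstituted benzene ring joined through C1 to C2′ of a 6-methylhepta-1,5-diene chain, whose C3′ carries the only stereocentre as an (S)-configured allylic angelate. The side chain stands para to the C4 methyl and meta to the C3 methoxy group. On a ready-made 1,4-dioxygenated 2-methoxy-3-methylbenzene, electrophiles go instead to C6 (para to OCH3), so a route from the arene must override the innate regiochemistry and carry two phenol protecting groups. C3′ has no neighbouring stereocentre to lean on and must be set by a catalyst; its ketone precursor has a CH2 group between carbonyl and prenyl alkene that slips easily into conjugation. The ester is an angelate, whose (Z)-alkene turns into the tiglate when the acyl group is activated, and it must end up on the secondary oxygen and not on the two more acidic phenols. The finished molecule tolerates little: air oxidises the electron-rich hydroquinone to the quinone, acid or palladium invite ionisation of the allylic ester and SN2′ closure of the ortho hydroxyl to a benzofuran, and base invites acyl migration.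

The feature that opens another approach is this. Ring carbons C2–C3–C4–C5 carry O, OCH3, CH3, O, which is the substituent array of a squaric-acid-derived cyclobutenedione. The para relation of the C2 and C5 hydroxyls is the signature of the thermal ring expansion of a 4-alkenyl-4-hydroxycyclobutenone. C6–C1–C2′–C1′ is, before aromatisation, a cross-conjugated 2,3-disubstituted buta-1,3-diene, which is what ethylene makes from an alkyne. The benzene ring therefore need not exist until the last step, and no phenol is ever protected.

## Retrosynthesis

18 to 15. The ring bond C5–C6 is cut and C5 is reconnected to C2 (retro-6π-electrocyclisation through cyclohexadienone 17, then retro-4π-opening through dienylketene 16). This leads to 4-hydroxycyclobutenone 15, an isomer of 18 that holds the whole skeleton and the ester but no arene. The cut is preferred to the arene/side-chain cut (C1–C2′) because the substitution pattern becomes a consequence of the ring construction and both phenols appear free, under neutral reagent-free conditions, in the last step. 15 needs no regioselective aromatic substitution and is the union of two small halves. The forward reaction must open the four-membered ring with the hydroxyl turning outward, close the six-membered ring faster than the ketene is trapped, and spare the angelate.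

15 to 14 and ethylene. Both C=CH2 bonds (the later C1–C6 ring bond and C2′=C1′) are cut at once, which is an ethylene–alkyne cross-metathesis of internal alkyne 14. The neighbouring option, a preformed 3-metallated buta-1,3-dien-2-yl carbinol as the nucleophile, needs organotin chemistry and several extra steps. The alkyne is the simplest carrier of the two sp2 carbons and comes from a propargylic alcohol. 14 is simpler by the diene and two carbons. The forward step must turn over at an internal alkyne flanked by two oxygenated carbons and leave the prenyl alkene alone.

14 to 12 and 13. The C3′–O bond is cut; forward, a Mitsunobu reaction of diol 12 with angelic acid 13, with inversion. This is preferred to acyl transfer because the carboxylate is the nucleophile and the angeloyl carbonyl is never activated. The tertiary hydroxyl cannot react, and no phenol exists yet, so the site-selectivity problem of the target (secondary OH against two phenols) never arises. The forward step needs the (R) carbinol.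

12 to 3 and 10. The bond between the alkyne terminus and the cyclobutenone carbinol carbon is cut; forward, dilithio species 11 of alkynol 10 adds to dione 3. Of the two carbonyl groups of 3, the one next to the methoxy-bearing carbon is a simple ketone and the other a vinylogous ester. Attack at the former places OCH3 at C3, beside the hydroxyl (C2) that neighbours the side chain, and CH3 at C4, para to the chain. The union is convergent and each half takes at most four steps.

10 to 9 to 8 to 5 and 6. The stereocentre is traced to ynone 8 (asymmetric transfer hydrogenation to 9, then desilylation). Alkynyl ketones are among the best substrates for this reduction, and the silyl group masks the alkyne terminus. 8 comes from Weinreb amide 5 (from acid 4) and lithium acetylide 7 of ethynyltrimethylsilane 6. The neighbouring cut, asymmetric alkynylation of 4-methylpent-3-enal, would need a labile β,γ-unsaturated aldehyde.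

3 to 1. The C–CH3 bond is cut; forward, methyllithium adds to dimethyl squarate 1 and the alkoxide 2 is converted into the dione by trifluoroacetic anhydride with loss of methanol.

## Roads not taken

Alternative 1: the most obvious cut is the C1–C2′ bond between arene and side chain. In the forward key step, the arylmagnesium bromide from 1-bromo-3-methoxy-2,5-bis(methoxymethoxy)-4-methylbenzene A1 would add across the terminal alkyne of (3S)-6-methylhept-5-en-1-yn-3-ol A2 (alkoxide-directed anti-carbomagnesiation, CuBr·SMe2 catalysis). This would give allylic alcohol A3, followed by angeloylation and removal of the two acetals. The chosen plan is better for three reasons: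
- A1 needs the metal at the position para to CH3 and meta to OCH3, which electrophilic halogenation does not choose, so it costs a sequence of differential protection and directed metalation.
- The two acetals must be removed at the end with acid, next to an ionisable allylic ester and an ortho phenol poised for SN2′ ring closure.
- In the chosen plan the ring is born with the right pattern and without any O-protection.

Alternative 2: cut the C3′–O bond with allylic transposition. In the forward key step, the (Z)-allylic trichloroacetimidate A4 would undergo asymmetric SN2′ esterification with angelic acid 13, catalysed by the chiral palladacycle [COP-OAc]2 (divalent palladium), as the enantiomer that delivers the (S) ester. This would give the bis(methoxymethyl) ether A5 of the target and create stereocentre, methylidene group and ester in one step. The chosen plan is better because the proven scope of this reaction is 3-monosubstituted allylic imidates. With the aryl group on the central carbon, anti-oxypalladation would place palladium on a tertiary benzylic carbon. The trisubstituted (Z)-alkene of A4 must itself be made stereoselectively, and the arene and deprotection problems of alternative 1 remain.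

Alternative 3: cut the ring by a Dötz benzannulation (bonds C1–C2, C2–C3 and C5–C6, with C2 coming from CO). In the forward key step, the Cr(CO)5 alkenyl(methoxy)carbene complex A6 would react with enyne ester A7 to give phenol A8. The chosen plan is better because A6 is a stoichiometric chromium reagent with an unusual β-methoxy group, and A7 is no easier to make than 14. A8 also carries C5–O as a methyl ether that must be told apart from the C3 methyl ether in a late demethylation. The squarate route gives both hydroxyls free and takes its regiochemistry from one predictable carbonyl addition.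

Key step: step 9

## Route

Step 1
Reactants: 1 dimethyl squarate (3,4-dimethoxycyclobut-3-ene-1,2-dione)
Product: 3 3-methoxy-4-methylcyclobut-3-ene-1,2-dione, via lithium cyclobutenolate 2 (not isolated)
Conditions: MeLi (1.05 equiv), THF, -78 °C; TFAA (1.3 equiv), -78 to 0 °C; aq. NaHCO3
Reagents that add atoms: methyllithium, C[Li]; water, O
Why: 1,2-addition of the organolithium to one of two equivalent carbonyl groups; trifluoroacetylation of the tertiary alkoxide lets it ionise to a methoxy-stabilised cyclobutenyl cation, which is hydrolysed with loss of methanol to the dione (standard squarate-to-cyclobutenedione protocol).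

Step 2
Reactants: 4 4-methylpent-3-enoic acid
Product: 5 N-methoxy-N,4-dimethylpent-3-enamide
Conditions: CDI, CH2Cl2, 0 °C to rt; MeNHOMe·HCl, rt
Reagents that add atoms: N,O-dimethylhydroxylamine hydrochloride, CNOC.Cl
Why: Weinreb amide formation through the acyl imidazole; the near-neutral conditions should leave the β,γ-alkene out of conjugation.

Step 3
Reactants: 6 ethynyltrimethylsilane; 5 N-methoxy-N,4-dimethylpent-3-enamide
Product: 8 6-methyl-1-(trimethylsilyl)hept-5-en-1-yn-3-one, via lithium acetylide 7 (not isolated)
Conditions: 6, n-BuLi, THF, -78 °C; then 5, -78 to -20 °C; poured into cold aq. NH4Cl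
Reagents that add atoms: none
Why: Weinreb ketone synthesis; the chelated tetrahedral intermediate survives until the cold, weakly acidic quench, so neither over-addition nor base-induced shift of the alkene into conjugation should occur.

Step 4
Reactants: 8 6-methyl-1-(trimethylsilyl)hept-5-en-1-yn-3-one
Product: 9 (3R)-6-methyl-1-(trimethylsilyl)hept-5-en-1-yn-3-ol
Conditions: Ru[(R,R)-TsNCH(Ph)CH(Ph)NH](p-cymene) (1 mol %), i-PrOH, rt
Reagents that add atoms: none
Why: Noyori asymmetric transfer hydrogenation of an alkynyl ketone under base-free conditions; the alkynyl group takes the place of the aryl group in the usual transition-state model, so the (R,R) catalyst should deliver hydride to the face that gives the (R) carbinol, and the acidic CH2 group is never exposed to base.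

Step 5
Reactants: 9 (3R)-6-methyl-1-(trimethylsilyl)hept-5-en-1-yn-3-ol
Product: 10 (3R)-6-methylhept-5-en-1-yn-3-ol
Conditions: K2CO3 (cat.), MeOH, rt
Reagents that add atoms: none
Why: Methanolysis of the alkynyl C–Si bond; the stereocentre is not involved.

Step 6
Reactants: 10 (3R)-6-methylhept-5-en-1-yn-3-ol; 3 3-methoxy-4-methylcyclobut-3-ene-1,2-dione
Product: 12 4-hydroxy-4-[(3R)-3-hydroxy-6-methylhept-5-en-1-yn-1-yl]-3-methoxy-2-methylcyclobut-2-en-1-one (both epimers at the ring carbinol carbon), via dilithio alkynolate 11 (not isolated)
Conditions: 10, n-BuLi (2.05 equiv), THF, -78 to -20 °C; cannulated into 3 in THF, -78 °C; sat. aq. NH4Cl, -78 °C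
Reagents that add atoms: none
Why: 1,2-addition of a lithium acetylide to a cyclobutenedione; the carbonyl next to the methoxy-bearing carbon is attacked because the other is deactivated as a vinylogous ester, and inverse addition with a cold quench should avoid double addition and ring opening of the alkoxide. The new ring stereocentre forms without control and is erased in step 9.

Step 7
Reactants: 12 4-hydroxy-4-[(3R)-3-hydroxy-6-methylhept-5-en-1-yn-1-yl]-3-methoxy-2-methylcyclobut-2-en-1-one; 13 angelic acid ((2Z)-2-methylbut-2-enoic acid)
Product: 14 (3S)-1-(1-hydroxy-2-methoxy-3-methyl-4-oxocyclobut-2-en-1-yl)-6-methylhept-5-en-1-yn-3-yl (2Z)-2-methylbut-2-enoate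
Conditions: PPh3, DIAD, THF, -20 to 0 °C
Reagents that add atoms: none
Why: Mitsunobu esterification; SN2 attack of the carboxylate on the alkoxyphosphonium ion of the secondary propargylic alcohol inverts C3 from (R) to (S), the tertiary hydroxyl is too hindered to be activated, and the (Z)-enoate should not isomerise because its carbonyl group is never activated.

Step 8
Reactants: 14 (3S)-1-(1-hydroxy-2-methoxy-3-methyl-4-oxocyclobut-2-en-1-yl)-6-methylhept-5-en-1-yn-3-yl (2Z)-2-methylbut-2-enoate
Product: 15 (4S)-2-(1-hydroxy-2-methoxy-3-methyl-4-oxocyclobut-2-en-1-yl)-7-methyl-3-methylideneocta-1,6-dien-4-yl (2Z)-2-methylbut-2-enoate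
Conditions: ethylene (4 bar), second-generation Grubbs catalyst RuCl2(=CHPh)(PCy3)(H2IMes) (10 mol %), CH2Cl2, 40 °C
Reagents that add atoms: ethylene, C=C
Why: Ethylene–alkyne cross-metathesis (enyne metathesis): the ruthenium methylidene adds to the alkyne, ethylene turns over the resulting vinylcarbene, and each alkyne carbon gains a methylidene group; internal alkynes with oxygen at both propargylic positions are a favourable substrate class, and excess ethylene at low temperature should protect the trisubstituted prenyl alkene and the thermally labile cyclobutenone.

Step 9
Reactants: 15 (4S)-2-(1-hydroxy-2-methoxy-3-methyl-4-oxocyclobut-2-en-1-yl)-7-methyl-3-methylideneocta-1,6-dien-4-yl (2Z)-2-methylbut-2-enoate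
Product: 18 (3S)-2-(2,5-dihydroxy-3-methoxy-4-methylphenyl)-6-methylhepta-1,5-dien-3-yl (2Z)-2-methylbut-2-enoate, via dienylketene 16 (not isolated), via cyclohexadienone 17 (not isolated)
Conditions: toluene (0.01 M, degassed), argon, 110 °C
Reagents that add atoms: none
Why: This is a Moore-type thermal ring expansion of a 4-alkenyl-4-hydroxycyclobutenone, the closest known reaction type and an established way to make substituted hydroquinones. Conrotatory 4π-electrocyclic opening of the bond between the carbonyl carbon and the carbinol carbon gives dienylketene 16; the hydroxyl group rotates outward, as donor substituents do, which turns the dien-2-yl group inward, cis to the ketene. Disrotatory 6π-electrocyclisation then joins the ketene carbon (later C5) to the terminal methylidene carbon supplied by ethylene (later C6) and closes the only new ring, the six-membered carbocycle of cyclohexa-2,4-dienone 17. Enolisation of 17 gives the benzene ring with both hydroxyls free. No stereocentre is formed: the two epimers of 15 converge because the ring carbinol carbon becomes aromatic C2, and C3′ lies outside the reacting π-system. The step needs periselectivity, meaning 6π closure must win over capture of the ketene by the hydroxyl (butenolide) and over closure onto the second methylidene group (a seven-membered ring); the outward rotation of OH and the s-cis array of ketene and inward vinyl group secure it. The regiochemistry of the arene was fixed by the carbonyl selectivity of step 6. Neutral, reagent-free conditions under argon should spare the angelate, the allylic C–O bond and the air-sensitive hydroquinone.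

## Compound list

1 | dimethyl squarate (3,4-dimethoxycyclobut-3-ene-1,2-dione) | COC1=C(OC)C(=O)C1=O | starting material
2 | lithium 2,3-dimethoxy-1-methyl-4-oxocyclobut-2-en-1-olate (racemic) | COC1=C(OC)C(C)(O[Li])C1=O | intermediate (not isolated)
3 | 3-methoxy-4-methylcyclobut-3-ene-1,2-dione | COC1=C(C)C(=O)C1=O | intermediate
4 | 4-methylpent-3-enoic acid | CC(C)=CCC(=O)O | starting material
5 | N-methoxy-N,4-dimethylpent-3-enamide | CON(C)C(=O)CC=C(C)C | intermediate
6 | ethynyltrimethylsilane | C#C[Si](C)(C)C | starting material
7 | lithium (trimethylsilyl)acetylide | [Li]C#C[Si](C)(C)C | intermediate (not isolated)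
8 | 6-methyl-1-(trimethylsilyl)hept-5-en-1-yn-3-one | C[Si](C)(C)C#CC(=O)CC=C(C)C | intermediate
9 | (3R)-6-methyl-1-(trimethylsilyl)hept-5-en-1-yn-3-ol | C[Si](C)(C)C#C[C@@H](CC=C(C)C)O | intermediate
10 | (3R)-6-methylhept-5-en-1-yn-3-ol | C#C[C@@H](CC=C(C)C)O | intermediate
11 | dilithio derivative of 10 (lithium alkoxide, lithium acetylide) | [Li]C#C[C@@H](CC=C(C)C)O[Li] | intermediate (not isolated)
12 | 4-hydroxy-4-[(3R)-3-hydroxy-6-methylhept-5-en-1-yn-1-yl]-3-methoxy-2-methylcyclobut-2-en-1-one (both epimers at the ring carbinol carbon) | CC1=C(OC)C(O)(C#C[C@@H](CC=C(C)C)O)C1=O | intermediate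
13 | angelic acid, (2Z)-2-methylbut-2-enoic acid | C/C=C(/C)C(=O)O | starting material
14 | (3S)-1-(1-hydroxy-2-methoxy-3-methyl-4-oxocyclobut-2-en-1-yl)-6-methylhept-5-en-1-yn-3-yl (2Z)-2-methylbut-2-enoate (both ring epimers) | CC1=C(OC)C(O)(C#C[C@H](CC=C(C)C)OC(=O)/C(C)=C\C)C1=O | intermediate
15 | (4S)-2-(1-hydroxy-2-methoxy-3-methyl-4-oxocyclobut-2-en-1-yl)-7-methyl-3-methylideneocta-1,6-dien-4-yl (2Z)-2-methylbut-2-enoate (both ring epimers) | C=C(C1(O)C(OC)=C(C)C1=O)C(=C)[C@H](CC=C(C)C)OC(=O)/C(C)=C\C | intermediate
16 | (Z)-dienylketene from ring opening of 15 | O=C=C(C)/C(OC)=C(O)\C(=C)C(=C)[C@H](CC=C(C)C)OC(=O)/C(C)=C\C | intermediate (not isolated)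
17 | 4-hydroxy-3-methoxy-2-methylcyclohexa-2,4-dien-1-one carrying the side chain at C5 | O=C1CC(C(=C)[C@H](CC=C(C)C)OC(=O)/C(C)=C\C)=C(O)C(OC)=C1C | intermediate (not isolated)
18 | (3S)-2-(2,5-dihydroxy-3-methoxy-4-methylphenyl)-6-methylhepta-1,5-dien-3-yl (2Z)-2-methylbut-2-enoate | C=C(c1cc(O)c(C)c(OC)c1O)[C@H](CC=C(C)C)OC(=O)/C(C)=C\C | target

## Step count and risks

Total: 9 steps. Longest linear sequence: 8 steps (steps 2 to 9, from acid 4); step 1 is a one-step side branch.

Least certain steps:

Step 9 (key step). The most likely failures are leakage of the ketene into a butenolide by intramolecular addition of the tertiary hydroxyl if inward rotation of OH competes, thermal Diels–Alder dimerisation of the cross-conjugated diene before the ring opens, and air oxidation of the hydroquinone during isolation. The fallback sets out from 15 and returns at 18. It changes the substrate class and separates ring construction from release of the phenol. Silylation of the tertiary hydroxyl (TMSCl, Et3N, CH2Cl2, 0 °C) would give the silyloxycyclobutenone F1, whose ketene cannot lactonise. The same thermolysis would give the mono-silylated hydroquinone F2 (silyl ether at the C2 oxygen), and dilute aqueous citric acid in THF at 0 °C would release 18.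

Step 8. Turnover may be slow at the hindered internal alkyne. The ruthenium vinylcarbene may be intercepted by the prenyl alkene (ring closure with loss of isobutene), the prenyl group may undergo ethenolysis, and the alkynylcyclobutenone may rearrange thermally if the temperature must be raised. The fallback sets out from Weinreb amide 5 and dione 3 and returns at 15; it builds the diene before the fragment union. It runs as follows:
- 2,3-Bis(trimethylstannyl)buta-1,3-diene F3 (from 1,4-dichlorobut-2-yne and Me3SnLi by twofold SN2′ substitution) would undergo one tin–lithium exchange (MeLi, THF, -78 °C) to 3-(trimethylstannyl)buta-1,3-dien-2-yllithium F4.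
- Acylation of this reagent by 5 would give stannyl dienone F5.
- Reduction with (S)-Me-CBS oxazaborolidine and catecholborane at -78 °C would give the (R)-stannyl dienol F6.
- Deprotonation and a second tin–lithium exchange (MeLi, 2.2 equiv), then addition to 3, would give diene diol F7.
- The Mitsunobu reaction of step 7 with 13 would convert F7 into 15.

Step 7. The (Z)-enoate may isomerise by conjugate addition and elimination of triphenylphosphine, configuration may erode through ionisation of the activated propargylic alcohol, and the basic betaine may fragment the hydroxycyclobutenone. The fallback sets out from 12 and returns at 14. Selective sulfonylation of the secondary hydroxyl (MsCl, Et3N, CH2Cl2, -30 °C) would give the methanesulfonate F8. Displacement by the caesium salt of 13 (Cs2CO3, 13, DMF, 0 °C to rt) would give 14 with the same inversion, without phosphine or azodicarboxylate.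

Step 6. Addition may be incomplete because the dilithio species aggregates or transfers a proton, and attack may lose selectivity between the two carbonyl groups or occur twice. The fallback sets out from 10 and returns at 12; it uses a mono-anion. The triethylsilyl ether F9 (TESCl, imidazole, CH2Cl2) would be lithiated with one equivalent of n-BuLi and added to 3 to give the silyl-protected adduct F10. HF·pyridine in THF/pyridine at 0 °C would then give 12.

## Further compounds

F1 | step 9 | (4S)-2-[2-methoxy-3-methyl-4-oxo-1-(trimethylsilyloxy)cyclobut-2-en-1-yl]-7-methyl-3-methylideneocta-1,6-dien-4-yl (2Z)-2-methylbut-2-enoate | C=C(C1(O[Si](C)(C)C)C(OC)=C(C)C1=O)C(=C)[C@H](CC=C(C)C)OC(=O)/C(C)=C\C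
F2 | step 9 | (3S)-2-[5-hydroxy-3-methoxy-4-methyl-2-(trimethylsilyloxy)phenyl]-6-methylhepta-1,5-dien-3-yl (2Z)-2-methylbut-2-enoate | C=C(c1cc(O)c(C)c(OC)c1O[Si](C)(C)C)[C@H](CC=C(C)C)OC(=O)/C(C)=C\C
F3 | step 8 | 2,3-bis(trimethylstannyl)buta-1,3-diene | C=C([Sn](C)(C)C)C(=C)[Sn](C)(C)C
F4 | step 8 | 3-(trimethylstannyl)buta-1,3-dien-2-yllithium | [Li]C(=C)C(=C)[Sn](C)(C)C
F5 | step 8 | 7-methyl-3-methylidene-2-(trimethylstannyl)octa-1,6-dien-4-one | C=C([Sn](C)(C)C)C(=C)C(=O)CC=C(C)C
F6 | step 8 | (4R)-7-methyl-3-methylidene-2-(trimethylstannyl)octa-1,6-dien-4-ol | C=C([Sn](C)(C)C)C(=C)[C@@H](CC=C(C)C)O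
F7 | step 8 | 4-hydroxy-4-[(4R)-4-hydroxy-7-methyl-3-methylideneocta-1,6-dien-2-yl]-3-methoxy-2-methylcyclobut-2-en-1-one | C=C(C1(O)C(OC)=C(C)C1=O)C(=C)[C@@H](CC=C(C)C)O
F8 | step 7 | (3R)-1-(1-hydroxy-2-methoxy-3-methyl-4-oxocyclobut-2-en-1-yl)-6-methylhept-5-en-1-yn-3-yl methanesulfonate | CC1=C(OC)C(O)(C#C[C@@H](CC=C(C)C)OS(C)(=O)=O)C1=O
F9 | step 6 | triethyl{[(3R)-6-methylhept-5-en-1-yn-3-yl]oxy}silane | C#C[C@@H](CC=C(C)C)O[Si](CC)(CC)CC
F10 | step 6 | 4-hydroxy-3-methoxy-2-methyl-4-[(3R)-6-methyl-3-(triethylsilyloxy)hept-5-en-1-yn-1-yl]cyclobut-2-en-1-one | CC1=C(OC)C(O)(C#C[C@@H](CC=C(C)C)O[Si](CC)(CC)CC)C1=O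
A1 | alternative 1 | 1-bromo-3-methoxy-2,5-bis(methoxymethoxy)-4-methylbenzene | COCOc1cc(Br)c(OCOC)c(OC)c1C
A2 | alternative 1 | (3S)-6-methylhept-5-en-1-yn-3-ol | C#C[C@H](CC=C(C)C)O
A3 | alternative 1 | (3S)-2-[3-methoxy-2,5-bis(methoxymethoxy)-4-methylphenyl]-6-methylhepta-1,5-dien-3-ol | C=C(c1cc(OCOC)c(C)c(OC)c1OCOC)[C@H](CC=C(C)C)O
A4 | alternative 2 | (2Z)-2-[3-methoxy-2,5-bis(methoxymethoxy)-4-methylphenyl]-6-methylhepta-2,5-dien-1-yl 2,2,2-trichloroethanimidate | N=C(OC/C(c1cc(OCOC)c(C)c(OC)c1OCOC)=C\CC=C(C)C)C(Cl)(Cl)Cl
A5 | alternative 2 | (3S)-2-[3-methoxy-2,5-bis(methoxymethoxy)-4-methylphenyl]-6-methylhepta-1,5-dien-3-yl (2Z)-2-methylbut-2-enoate | C=C(c1cc(OCOC)c(C)c(OC)c1OCOC)[C@H](CC=C(C)C)OC(=O)/C(C)=C\C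
A6 | alternative 3 | pentacarbonyl[(2E)-1,3-dimethoxy-2-methylprop-2-en-1-ylidene]chromium | CO/C=C(\C)C(OC)=[Cr](=C=O)(=C=O)(=C=O)(=C=O)=C=O
A7 | alternative 3 | (3S)-2-ethynyl-6-methylhepta-1,5-dien-3-yl (2Z)-2-methylbut-2-enoate | C#CC(=C)[C@H](CC=C(C)C)OC(=O)/C(C)=C\C
A8 | alternative 3 | (3S)-2-(2-hydroxy-3,5-dimethoxy-4-methylphenyl)-6-methylhepta-1,5-dien-3-yl (2Z)-2-methylbut-2-enoate | C=C(c1cc(OC)c(C)c(OC)c1O)[C@H](CC=C(C)C)OC(=O)/C(C)=C\C
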